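The cyclobutane ring is disconnected at its two CH–C(quaternary) bonds, C2–C3 and C1–C4 (C1 = CH–CO2H, C2 = CH–CO2Me, C3/C4 = C(CH3)(pyranonyl)). This exploits the latent mirror plane of the ring: cis C1/C2 carboxyls are a maleic anhydride, cis C3/C4 a Z-tetrasubstituted alkene. One sensitized [2+2] photocycloaddition of maleic anhydride with 2,5-dimethoxy-2,3,4,5-tetramethyl-2,5-dihydrofuran, a ring-locked equivalent of (Z)-3,4-dimethylhex-3-ene-2,5-dione, forms both bonds and all four stereocentres (cis-anti-cis). The temporary bis-ketal ring is then opened to two cis acetyl groups, each annulated to a 4-methoxy-3-methyl-2-pyranone, and the meso anhydride is desymmetrized by alkaloid-mediated methanolysis.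

Key step: step 3

Remark 1: the sense of induction in step 8 is assigned by analogy with cis-fused bicyclic meso anhydrides, which quinine and quinidine open at opposite enantiotopic carbonyls; quinidine is taken to open the carbonyl on the carbon that becomes C2, and quinine would give the mirror-image half-ester.
Remark 2: methylmalonyl dichloride (9) is treated as purchasable; it is otherwise one step from methylmalonic acid and SOCl2.

Step 1
Reactants: 1 3,4-dimethylhexane-2,5-dione (commercial mixture of diastereomers)
Product: 2 2,3,4,5-tetramethylfuran
Conditions: p-toluenesulfonic acid monohydrate (5 mol %), toluene, reflux, Dean–Stark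
Reagents that add atoms: none
Why: Paal–Knorr cyclodehydration of a 1,4-diketone to the furan, in which both diastereomers of 1 converge because C3 and C4 become sp2.

Step 2
Reactants: 2 2,3,4,5-tetramethylfuran
Product: 3 2,5-dimethoxy-2,3,4,5-tetramethyl-2,5-dihydrofuran (cis/trans mixture at C2/C5, used as such)
Conditions: Br2 (1.0 equiv), Na2CO3 (2.5 equiv), MeOH, −40 °C to 0 °C
Reagents that add atoms: methanol, CO
Why: Oxidative 1,4-dimethoxylation of an electron-rich furan (bromine/methanol, Clauson-Kaas type) should give the 2,5-dihydrofuran bis-ketal, whose cis/trans ratio is irrelevant because both ketal carbons are hydrolysed in step 4.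

Step 3
Reactants: 3 2,5-dimethoxy-2,3,4,5-tetramethyl-2,5-dihydrofuran; 4 maleic anhydride
Product: 5 cis-anti-cis 3,5-dimethoxy-2,3,5,6-tetramethyl-4,9-dioxatricyclo[5.3.0.0(2,6)]decane-8,10-dione (anhydride ring and the two cyclobutane methyl groups on one face of the cyclobutane, tetrahydrofuran ring on the other; epimers at the ketal carbons)
Conditions: hν (medium-pressure mercury lamp, Pyrex filter, λ > 290 nm), acetone (solvent and triplet sensitizer), 3 (3 equiv), freshly sublimed 4, −20 °C, argon
Reagents that add atoms: none
Why: Triplet maleic anhydride, populated by energy transfer from acetone, adds to the ring double bond of 3 to give a triplet 1,4-biradical that closes after intersystem crossing, so that the CH–C(quaternary) bond C2–C3 of the target and its mirror partner C1–C4 are made in one operation. The closest known reaction type is the sensitized [2+2] photocycloaddition of maleic anhydride to cyclic tri- and tetrasubstituted alkenes such as 2,5-dihydrofurans and ring-fusion alkenes (propellane synthesis). The cyclobutane is the only ring closed, by an intermolecular [2+2] cycloaddition whose second bond forms by collapse of the 1,4-biradical. C1 and C2 are cis because they stay inside the five-membered anhydride, C3 and C4 are cis because the dihydrofuran ring forbids both E/Z isomerization of the alkene and bond rotation in the biradical, and the anhydride should end on the methyl face (cis-anti-cis) because the other approach would stack the two five-membered rings and the out-of-plane ketal substituents. The step needs cross-addition instead of anhydride dimerization and ring closure instead of hydrogen transfer: the first is secured by the non-absorbing, electron-rich alkene in excess, the second by the two radical centres being held 1,4 in a rigid bicycle at low temperature.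

Step 4
Reactants: 5 cis-anti-cis tricyclic bis-ketal anhydride
Product: 7 6,7-diacetyl-6,7-dimethyl-3-oxabicyclo[3.2.0]heptane-2,4-dione (meso; acetyl groups cis to each other and trans to the anhydride ring; methyl groups on the anhydride face), via diketo diacid 6 (not isolated)
Conditions: 1 M aq. HCl, THF, 20 °C; evaporate; Ac2O, 60 °C
Reagents that add atoms: water, O
Why: Acid-catalysed hydrolysis of the cyclic bis-ketal unmasks the 1,4-diketone without touching a stereocentre (furan formation is impossible because both carbons between the carbonyls are quaternary), and acetic anhydride re-closes the diacid to the anhydride, which can only be cis-fused and therefore keeps C1 and C2 cis.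

Step 5
Reactants: 7 6,7-diacetyl-6,7-dimethyl-3-oxabicyclo[3.2.0]heptane-2,4-dione
Product: 8 6,7-dimethyl-6,7-bis[1-(trimethylsilyloxy)ethenyl]-3-oxabicyclo[3.2.0]heptane-2,4-dione (same relative configuration as 7)
Conditions: TMSOTf (2.2 equiv), Et3N (3 equiv), CH2Cl2, 0 °C; non-aqueous work-up (pentane)
Reagents that add atoms: trimethylsilyl trifluoromethanesulfonate, C[Si](C)(C)OS(=O)(=O)C(F)(F)F
Why: Soft enolisation (silyl triflate/amine) should silylate each methyl ketone at its only enolisable side, the CH3 group, whereas enolisation of the anhydride would put an sp2 carbon at the 4/5 ring fusion and is disfavoured.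

Step 6
Reactants: 8 bis(silyl enol ether); 9 methylmalonyl dichloride
Product: 10 6,7-bis(4-hydroxy-3-methyl-2-oxo-2H-pyran-6-yl)-6,7-dimethyl-3-oxabicyclo[3.2.0]heptane-2,4-dione (meso; pyranonyl groups cis to each other, trans to the anhydride ring)
Conditions: 9 (2.2 equiv), Et2O, −78 °C to 20 °C; volatiles removed, non-aqueous trituration
Reagents that add atoms: none
Why: Pyranone annulation of silyl enol ethers with a malonyl dichloride: C-acylation of each enol ether terminus by one acid chloride and lactonisation of the resulting enol onto the second should build both 4-hydroxy-3-methyl-2-pyranone rings with unambiguous regiochemistry (ketone carbon becomes C6, its methyl becomes C5), and the acid chloride does not react with the anhydride.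

Step 7
Reactants: 10 bis(4-hydroxypyranonyl) anhydride
Product: 11 6,7-bis(4-methoxy-3-methyl-2-oxo-2H-pyran-6-yl)-6,7-dimethyl-3-oxabicyclo[3.2.0]heptane-2,4-dione (meso; same relative configuration)
Conditions: Me2SO4 (2.5 equiv), K2CO3 (anhydrous, 3 equiv), dry acetone, 20 °C
Reagents that add atoms: dimethyl sulfate, COS(=O)(=O)OC
Why: O-Methylation of the vinylogous-acid hydroxyls (pKa near 5) with dimethyl sulfate and K2CO3 in acetone, conditions that favour the 4-methoxy-2-pyranone over the 2-methoxy-4-pyranone isomer, while the anhydride, which carries no acidic proton, should stay intact under anhydrous conditions.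

Step 8
Reactants: 11 meso bis(4-methoxypyranonyl) anhydride
Product: 12 (1S,2R,3S,4R)-2-(methoxycarbonyl)-3,4-bis(4-methoxy-3-methyl-2-oxo-2H-pyran-6-yl)-3,4-dimethylcyclobutane-1-carboxylic acid (CNP0481603.1)
Conditions: quinidine (1.1 equiv), MeOH (3 equiv), toluene/CH2Cl2, −55 °C; then 1 M aq. HCl wash
Reagents that add atoms: methanol, CO
Why: Cinchona-alkaloid-mediated enantiotopos-selective methanolysis of a meso anhydride (general-base delivery of methanol by the quinuclidine nitrogen) opens one of the two mirror-related carbonyls, and because 11 is meso this single event should fix the absolute configuration of all four stereocentres as (1S,2R,3S,4R).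

Compound list
1 | 3,4-dimethylhexane-2,5-dione (diastereomer mixture) | CC(=O)C(C)C(C)C(C)=O | starting material
2 | 2,3,4,5-tetramethylfuran | Cc1oc(C)c(C)c1C | intermediate
3 | 2,5-dimethoxy-2,3,4,5-tetramethyl-2,5-dihydrofuran (cis/trans mixture) | COC1(C)OC(C)(OC)C(C)=C1C | intermediate
4 | maleic anhydride | O=C1OC(=O)C=C1 | starting material
5 | cis-anti-cis 3,5-dimethoxy-2,3,5,6-tetramethyl-4,9-dioxatricyclo[5.3.0.0(2,6)]decane-8,10-dione (ketal epimers) | O=C2[C@@H]1[C@H](C(=O)O2)[C@@](C)(C3(C)OC)[C@@]1(C)C(C)(OC)O3 | intermediate
6 | meso 3,4-diacetyl-3,4-dimethylcyclobutane-1,2-dicarboxylic acid (carboxyls cis, acetyls cis, carboxyls trans to acetyls) | OC(=O)[C@@H]1[C@H](C(=O)O)[C@@](C)(C(C)=O)[C@@]1(C)C(C)=O | intermediate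
7 | meso 6,7-diacetyl-6,7-dimethyl-3-oxabicyclo[3.2.0]heptane-2,4-dione | O=C2[C@@H]1[C@H](C(=O)O2)[C@@](C)(C(C)=O)[C@@]1(C)C(C)=O | intermediate
8 | meso 6,7-dimethyl-6,7-bis[1-(trimethylsilyloxy)ethenyl]-3-oxabicyclo[3.2.0]heptane-2,4-dione | O=C2[C@@H]1[C@H](C(=O)O2)[C@@](C)(C(=C)O[Si](C)(C)C)[C@@]1(C)C(=C)O[Si](C)(C)C | intermediate
9 | methylmalonyl dichloride | CC(C(=O)Cl)C(=O)Cl | starting material
10 | meso 6,7-bis(4-hydroxy-3-methyl-2-oxo-2H-pyran-6-yl)-6,7-dimethyl-3-oxabicyclo[3.2.0]heptane-2,4-dione | O=C2[C@@H]1[C@H](C(=O)O2)[C@@](C)(c3cc(O)c(C)c(=O)o3)[C@@]1(C)c4cc(O)c(C)c(=O)o4 | intermediate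
11 | meso 6,7-bis(4-methoxy-3-methyl-2-oxo-2H-pyran-6-yl)-6,7-dimethyl-3-oxabicyclo[3.2.0]heptane-2,4-dione | O=C2[C@@H]1[C@H](C(=O)O2)[C@@](C)(c3cc(OC)c(C)c(=O)o3)[C@@]1(C)c4cc(OC)c(C)c(=O)o4 | intermediate
12 | (1S,2R,3S,4R)-2-(methoxycarbonyl)-3,4-bis(4-methoxy-3-methyl-2-oxo-2H-pyran-6-yl)-3,4-dimethylcyclobutane-1-carboxylic acid | COC(=O)[C@@H]1[C@H](C(=O)O)[C@@](C)(c2cc(OC)c(C)c(=O)o2)[C@@]1(C)c1cc(OC)c(C)c(=O)o1 | target

Total step count: 8. Longest linear sequence: 8 steps (1 to 12).

Steps most likely to fail

Step 3 (photocycloaddition). Hydrogen transfer inside the 1,4-biradical (ene-type products) or self-dimerization of 4 may outrun ring closure at the hindered tetrasubstituted alkene. In that case the two carboxyl carbons are delivered by an enedione chromophore and released by oxidative ring degradation. Setting out from 3, irradiation (λ about 350 nm, CH2Cl2) with purchased cyclopent-4-ene-1,3-dione (O=C1CC(=O)C=C1) should give cis-anti-cis 3,5-dimethoxy-2,3,5,6-tetramethyl-4-oxatricyclo[5.3.0.0(2,6)]decane-8,10-dione F1. Its ring methylene between the two carbonyls is then excised with NaIO4 (4 equiv) in aqueous dioxane, a 1,3-diketone cleavage to two carboxylic acids and CO2. The acidic medium hydrolyses the ketals at the same time, so the diketo diacid 6 results and the route is rejoined at 6, at the acetic anhydride stage of step 4.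

Step 6 (double pyranone annulation). The hydrogen chloride released by the first annulation may protodesilylate the second enol ether, or the two neighbouring arms may cross-react. The pyranones are then built from the diketone itself without silyl enol ethers. Setting out from 7, heating (about 200 °C, diphenyl ether) with bis(2,4,6-trichlorophenyl) 2-methylmalonate F2 (made from methylmalonic acid, 2,4,6-trichlorophenol and POCl3) is a thermal active-ester condensation. It acylates each ketone enol at carbon and lactonises with loss of trichlorophenol, and the route is rejoined at 10.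

Step 7 (O-methylation beside the anhydride). Carbonate or pyranolate may open the anhydride, and the liberated carboxylates would then be esterified irreversibly, which removes the meso anhydride needed for step 8. The anhydride is then given up on purpose and the desymmetrization is moved to an enzyme. Setting out from 10, exhaustive methylation (excess Me2SO4, K2CO3, acetone containing methanol) should give meso dimethyl 3,4-bis(4-methoxy-3-methyl-2-oxo-2H-pyran-6-yl)-3,4-dimethylcyclobutane-1,2-dicarboxylate F3. Enantiotopos-selective monohydrolysis with pig liver esterase (pH 7 phosphate buffer, DMSO co-solvent; an esterase/lipase panel is screened for hydrolysis of the C1 ester) should then give the half-ester, and the route is rejoined at 12.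

Further compounds
F1 | step 3 | cis-anti-cis 3,5-dimethoxy-2,3,5,6-tetramethyl-4-oxatricyclo[5.3.0.0(2,6)]decane-8,10-dione (ketal epimers) | O=C2[C@@H]1[C@H](C(=O)C2)[C@@](C)(C3(C)OC)[C@@]1(C)C(C)(OC)O3
F2 | step 6 | bis(2,4,6-trichlorophenyl) 2-methylmalonate | CC(C(=O)Oc1c(Cl)cc(Cl)cc1Cl)C(=O)Oc1c(Cl)cc(Cl)cc1Cl
F3 | step 7 | meso dimethyl 3,4-bis(4-methoxy-3-methyl-2-oxo-2H-pyran-6-yl)-3,4-dimethylcyclobutane-1,2-dicarboxylate | COC(=O)[C@@H]1[C@H](C(=O)OC)[C@@](C)(c2cc(OC)c(C)c(=O)o2)[C@@]1(C)c1cc(OC)c(C)c(=O)o1
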